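## Retrosynthetic overview

- Target 20 ⇐ desilylation of Z‑silyl‑enyne 19 ⇐ Peterson olefination of aldehyde 17 ⇐ ozonolysis of allyl oxocane 16 ⇐ acetylation of chlorohydrin 15.
- Oxocane ring (formed second) ⇐ chlorinative ring expansion of 2,5‑cis‑oxolane 13: the ring oxygen displaces the C6 sulfonate (inversion), and chloride opens the bicyclic oxonium at C9 (inversion).
- Oxolane ring (formed first) ⇐ 5‑endo opening of the (9S,10S)‑epoxide 11 (Shi epoxidation of the E‑C9=C10 alkene) by the C12 hydroxyl.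
- C9=C10 ⇐ cross‑metathesis of bromohydrin ether 5 with pent‑4‑enal; the C12/C13 and C6/C7 halohydrins ⇐ organocatalytic α‑halogenation of an aldehyde followed by anti‑selective allylboration.

Locants C1–C15 in the explanations are those of the target chain (C1 = alkyne CH, C15 = methyl).

Assumption: the sense of induction of each named chiral catalyst is quoted from memory, so the catalyst enantiomer that gives the configuration drawn is the one meant; reagent 18 and the dibromodienone of step 1 are taken as purchasable.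

## Route

Step 1
Reactants: 1 butanal; 2 allylboronic acid pinacol ester
Product: 4 (4R,5S)-5-bromohept-1-en-4-ol, via (S)-2-bromobutanal 3 (not isolated)
Conditions: (2R,5R)-2,5-diphenylpyrrolidine (20 mol%), PhCO2H (20 mol%), 4,4-dibromo-2,6-di-tert-butylcyclohexa-2,5-dienone, CH2Cl2/pentane, −40 °C; cold SiO2 filtration; then 2, (R)-TRIP phosphoric acid (5 mol%), toluene, −30 °C
Reagents that add atoms: 4,4-dibromo-2,6-di-tert-butylcyclohexa-2,5-dienone, O=C1C(C(C)(C)C)=CC(Br)(Br)C=C1C(C)(C)C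
Why: Enamine‑catalysed asymmetric α‑bromination sets C13 (S) as the first stereocentre, and the chiral phosphoric acid‑catalysed allylboration adds to the Re face, which is also the Cornforth (anti) face of the α‑bromo aldehyde, so C12 is set as R.

Step 2
Reactants: 4 (4R,5S)-5-bromohept-1-en-4-ol
Product: 5 {[(4R,5S)-5-bromohept-1-en-4-yl]oxy}triethylsilane
Conditions: Et3SiOTf, 2,6-lutidine, CH2Cl2, −78 °C
Reagents that add atoms: triethylsilyl trifluoromethanesulfonate, CC[Si](CC)(CC)OS(=O)(=O)C(F)(F)F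
Why: Silyl ether formation masks the bromohydrin hydroxyl, which blocks epoxide closure under the basic epoxidation of step 6 and keeps C12–OH out of the sulfonylation of step 5.

Step 3
Reactants: 5 {[(4R,5S)-5-bromohept-1-en-4-yl]oxy}triethylsilane; 6 pent-4-enal
Product: 7 (4E,7R,8S)-8-bromo-7-(triethylsilyloxy)dec-4-enal
Conditions: 6 (4 equiv), second-generation Hoveyda–Grubbs catalyst RuCl2(H2IMes)(=CH-C6H4-2-OiPr) (5 mol%), CH2Cl2, 40 °C
Reagents that add atoms: none
Why: Olefin cross‑metathesis of two unhindered terminal alkenes, driven by loss of ethene, gives the thermodynamically preferred E‑C9=C10 alkene; the excess of cheap 6 suppresses homodimer of 5, and residual Z isomer is removed by chromatography.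

Step 4
Reactants: 7 (4E,7R,8S)-8-bromo-7-(triethylsilyloxy)dec-4-enal; 2 allylboronic acid pinacol ester
Product: 9 (4R,5S,7E,10R,11S)-11-bromo-5-chloro-10-(triethylsilyloxy)trideca-1,7-dien-4-ol, via (2S)-2-chloro aldehyde 8 (not isolated)
Conditions: (2R,5R)-2,5-diphenylpyrrolidine (10 mol%), N-chlorosuccinimide, CH2Cl2, 0 °C; cold SiO2 filtration; then 2, (R)-TRIP phosphoric acid (5 mol%), toluene, −30 °C
Reagents that add atoms: N-chlorosuccinimide, ClN1C(=O)CCC1=O
Why: Enamine‑catalysed asymmetric α‑chlorination sets C7 (S) under catalyst control (the remote stereocentres do not interfere), and the matched phosphoric acid‑catalysed, Cornforth‑selective allylboration gives the anti chlorohydrin, C6 (R).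

Step 5
Reactants: 9 (4R,5S,7E,10R,11S)-11-bromo-5-chloro-10-(triethylsilyloxy)trideca-1,7-dien-4-ol
Product: 10 (4R,5S,7E,10R,11S)-11-bromo-5-chloro-10-(triethylsilyloxy)trideca-1,7-dien-4-yl chloromethanesulfonate
Conditions: ClCH2SO2Cl, pyridine, CH2Cl2, 0 °C
Reagents that add atoms: chloromethanesulfonyl chloride, ClCS(Cl)(=O)=O
Why: Sulfonylation of the only free hydroxyl installs, with retention at C6, a chromatography‑stable leaving group about a hundred times more reactive than a mesylate, before any other hydroxyl exists in the molecule.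

Step 6
Reactants: 10 (4R,5S,7E,10R,11S)-11-bromo-5-chloro-10-(triethylsilyloxy)trideca-1,7-dien-4-yl chloromethanesulfonate
Product: 11 (4R,5S)-6-{(2S,3S)-3-[(2R,3S)-3-bromo-2-(triethylsilyloxy)pentyl]oxiran-2-yl}-5-chlorohex-1-en-4-yl chloromethanesulfonate
Conditions: ent-Shi ketone (L-fructose-derived, 30 mol%), KHSO5 (Oxone), K2CO3, Bu4NHSO4, MeCN/CH2(OMe)2–aqueous Na2B4O7 buffer (pH 10.5), 0 °C
Reagents that add atoms: potassium peroxymonosulfate KHSO5, [K+].[O-]S(=O)(=O)OO
Why: Shi asymmetric epoxidation (chiral dioxirane, reagent control) converts the trans‑disubstituted C9=C10 alkene into the (9S,10S)‑epoxide, while the terminal allyl alkene, a poor substrate for this catalyst, is left intact.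

Step 7
Reactants: 11 (4R,5S)-6-{(2S,3S)-3-[(2R,3S)-3-bromo-2-(triethylsilyloxy)pentyl]oxiran-2-yl}-5-chlorohex-1-en-4-yl chloromethanesulfonate
Product: 13 (4R,5S)-6-{(2R,3S,5R)-5-[(1S)-1-bromopropyl]-3-hydroxyoxolan-2-yl}-5-chlorohex-1-en-4-yl chloromethanesulfonate, via desilylated epoxy alcohol 12 (not isolated)
Conditions: TsOH·H2O (20 mol%), MeOH (5 equiv), CH2Cl2, 0 °C to rt
Reagents that add atoms: none
Why: Acid removes the silyl group and the freed C12 hydroxyl opens the 3,4‑epoxy alcohol at C9 in a 5‑endo epoxide opening (the 4‑exo mode is strained), with inversion to 9R, giving the 2,5‑cis‑oxolane stereospecifically with C10–OH trans to both side chains.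

Step 8
Reactants: 13 (4R,5S)-6-{(2R,3S,5R)-5-[(1S)-1-bromopropyl]-3-hydroxyoxolan-2-yl}-5-chlorohex-1-en-4-yl chloromethanesulfonate
Product: 15 (2R,4S,5S,7S,8S)-2-[(1S)-1-bromopropyl]-5,7-dichloro-8-(prop-2-en-1-yl)oxocan-4-ol, via bicyclic oxonium ion 14 (not isolated)
Conditions: ZnCl2 (2.5 equiv, 1 M in Et2O), 2,6-di-tert-butyl-4-methylpyridine (0.3 equiv), MeNO2, 0 to 60 °C
Reagents that add atoms: zinc dichloride ZnCl2, [Zn+2].[Cl-].[Cl-]
Why: Proposed new method: a zinc chloride‑mediated chlorinative ring expansion in which Zn‑assisted loss of the chloromesylate with backside participation of the oxolane oxygen (5‑exo‑tet, C6 R→S) gives the 1‑oxoniabicyclo[3.3.0]octane ion 14, and the zinc‑bound C10 hydroxyl, which lies anti to the C9–O+ bond and cannot close the strained trans‑epoxide, delivers chloride through a five‑membered transition state to the ring‑fusion carbon C9 (inversion, 9R→9S), cleaving the shared C–O bond to the oxocane; the closest known reactions are the zinc acetate ring expansion of tetrahydrofuranyl chloromesylates through bicyclic oxonium ions (Nakata type), the bromonium‑induced tetrahydrofuran‑to‑oxocane expansion with internal capture at the ring‑fusion carbon, and the solvolytic interconversion of 3‑(oxolan‑2‑yl)propyl and oxocan‑5‑yl sulfonates.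

Step 9
Reactants: 15 (2R,4S,5S,7S,8S)-2-[(1S)-1-bromopropyl]-5,7-dichloro-8-(prop-2-en-1-yl)oxocan-4-ol
Product: 16 (2R,4S,5S,7S,8S)-2-[(1S)-1-bromopropyl]-5,7-dichloro-8-(prop-2-en-1-yl)oxocan-4-yl acetate
Conditions: Ac2O, pyridine, DMAP (5 mol%), CH2Cl2, 0 °C
Reagents that add atoms: acetic anhydride, CC(=O)OC(C)=O
Why: Acylation under weakly basic conditions caps C10–OH without alkoxide formation, so the trans‑chlorohydrin cannot close to an epoxide.

Step 10
Reactants: 16 (2R,4S,5S,7S,8S)-2-[(1S)-1-bromopropyl]-5,7-dichloro-8-(prop-2-en-1-yl)oxocan-4-yl acetate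
Product: 17 (2R,4S,5S,7S,8S)-2-[(1S)-1-bromopropyl]-5,7-dichloro-8-(2-oxoethyl)oxocan-4-yl acetate
Conditions: O3, CH2Cl2, −78 °C; then PPh3, −78 °C to rt
Reagents that add atoms: ozone, [O-][O+]=O
Why: Ozonolysis with reductive work‑up cleaves the only alkene left in the molecule to the C4 aldehyde and touches no stereocentre.

Step 11
Reactants: 17 (2R,4S,5S,7S,8S)-2-[(1S)-1-bromopropyl]-5,7-dichloro-8-(2-oxoethyl)oxocan-4-yl acetate; 18 1,3-bis(triisopropylsilyl)propyne
Product: 19 (2R,4S,5S,7S,8S)-2-[(1S)-1-bromopropyl]-5,7-dichloro-8-[(2Z)-5-(triisopropylsilyl)pent-2-en-4-yn-1-yl]oxocan-4-yl acetate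
Conditions: 18, n-BuLi, THF, −78 °C, 30 min; then 17, −78 to −20 °C
Reagents that add atoms: none
Why: Yamamoto–Peterson olefination with the lithiated bis‑silylpropyne adds to the aldehyde faster than to the acetate at −78 °C and eliminates syn to give the Z‑enyne (typically about 20:1).

Step 12
Reactants: 19 (2R,4S,5S,7S,8S)-2-[(1S)-1-bromopropyl]-5,7-dichloro-8-[(2Z)-5-(triisopropylsilyl)pent-2-en-4-yn-1-yl]oxocan-4-yl acetate
Product: 20 (2R,4S,5S,7S,8S)-2-[(1S)-1-bromopropyl]-5,7-dichloro-8-[(2Z)-pent-2-en-4-yn-1-yl]oxocan-4-yl acetate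
Conditions: Bu4NF/AcOH (1:1), THF, 0 °C
Reagents that add atoms: none
Why: Fluoride‑mediated C–Si cleavage of the alkynylsilane, buffered with acetic acid so that the acetate and the secondary halides survive, gives the target (6S,7S,9S,10S,12R,13S by chain numbering).

## Compound list

1 | butanal | CCCC=O | starting material
2 | allylboronic acid pinacol ester (2-allyl-4,4,5,5-tetramethyl-1,3,2-dioxaborolane) | C=CCB1OC(C)(C)C(C)(C)O1 | starting material
3 | (S)-2-bromobutanal | CC[C@H](Br)C=O | intermediate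
4 | (4R,5S)-5-bromohept-1-en-4-ol | CC[C@H](Br)[C@H](O)CC=C | intermediate
5 | {[(4R,5S)-5-bromohept-1-en-4-yl]oxy}triethylsilane | CC[C@H](Br)[C@H](O[Si](CC)(CC)CC)CC=C | intermediate
6 | pent-4-enal | C=CCCC=O | starting material
7 | (4E,7R,8S)-8-bromo-7-(triethylsilyloxy)dec-4-enal | CC[C@H](Br)[C@H](O[Si](CC)(CC)CC)C/C=C/CCC=O | intermediate
8 | (2S,4E,7R,8S)-8-bromo-2-chloro-7-(triethylsilyloxy)dec-4-enal | CC[C@H](Br)[C@H](O[Si](CC)(CC)CC)C/C=C/C[C@H](Cl)C=O | intermediate
9 | (4R,5S,7E,10R,11S)-11-bromo-5-chloro-10-(triethylsilyloxy)trideca-1,7-dien-4-ol | CC[C@H](Br)[C@H](O[Si](CC)(CC)CC)C/C=C/C[C@H](Cl)[C@H](O)CC=C | intermediate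
10 | (4R,5S,7E,10R,11S)-11-bromo-5-chloro-10-(triethylsilyloxy)trideca-1,7-dien-4-yl chloromethanesulfonate | CC[C@H](Br)[C@H](O[Si](CC)(CC)CC)C/C=C/C[C@H](Cl)[C@H](OS(=O)(=O)CCl)CC=C | intermediate
11 | (4R,5S)-6-{(2S,3S)-3-[(2R,3S)-3-bromo-2-(triethylsilyloxy)pentyl]oxiran-2-yl}-5-chlorohex-1-en-4-yl chloromethanesulfonate | CC[C@H](Br)[C@H](O[Si](CC)(CC)CC)C[C@@H]1O[C@H]1C[C@H](Cl)[C@H](OS(=O)(=O)CCl)CC=C | intermediate
12 | (4R,5S)-6-{(2S,3S)-3-[(2R,3S)-3-bromo-2-hydroxypentyl]oxiran-2-yl}-5-chlorohex-1-en-4-yl chloromethanesulfonate | CC[C@H](Br)[C@H](O)C[C@@H]1O[C@H]1C[C@H](Cl)[C@H](OS(=O)(=O)CCl)CC=C | intermediate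
13 | (4R,5S)-6-{(2R,3S,5R)-5-[(1S)-1-bromopropyl]-3-hydroxyoxolan-2-yl}-5-chlorohex-1-en-4-yl chloromethanesulfonate | CC[C@H](Br)[C@H]1C[C@H](O)[C@H](O1)C[C@H](Cl)[C@H](OS(=O)(=O)CCl)CC=C | intermediate
14 | (2S,3S,5R,6S,8R)-8-[(1S)-1-bromopropyl]-3-chloro-6-hydroxy-2-(prop-2-en-1-yl)-1-oxoniabicyclo[3.3.0]octane chloromethanesulfonate | C=CC[C@@H]1[O+]2[C@@H]([C@@H](Br)CC)C[C@H](O)[C@H]2C[C@@H]1Cl.[O-]S(=O)(=O)CCl | intermediate
15 | (2R,4S,5S,7S,8S)-2-[(1S)-1-bromopropyl]-5,7-dichloro-8-(prop-2-en-1-yl)oxocan-4-ol | C=CC[C@@H]1O[C@@H]([C@@H](Br)CC)C[C@H](O)[C@@H](Cl)C[C@@H]1Cl | intermediate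
16 | (2R,4S,5S,7S,8S)-2-[(1S)-1-bromopropyl]-5,7-dichloro-8-(prop-2-en-1-yl)oxocan-4-yl acetate | C=CC[C@@H]1O[C@@H]([C@@H](Br)CC)C[C@H](OC(C)=O)[C@@H](Cl)C[C@@H]1Cl | intermediate
17 | (2R,4S,5S,7S,8S)-2-[(1S)-1-bromopropyl]-5,7-dichloro-8-(2-oxoethyl)oxocan-4-yl acetate | O=CC[C@@H]1O[C@@H]([C@@H](Br)CC)C[C@H](OC(C)=O)[C@@H](Cl)C[C@@H]1Cl | intermediate
18 | 1,3-bis(triisopropylsilyl)propyne | CC(C)[Si](C(C)C)(C(C)C)CC#C[Si](C(C)C)(C(C)C)C(C)C | starting material
19 | (2R,4S,5S,7S,8S)-2-[(1S)-1-bromopropyl]-5,7-dichloro-8-[(2Z)-5-(triisopropylsilyl)pent-2-en-4-yn-1-yl]oxocan-4-yl acetate | CC(C)[Si](C(C)C)(C(C)C)C#C/C=C\C[C@@H]1O[C@@H]([C@@H](Br)CC)C[C@H](OC(C)=O)[C@@H](Cl)C[C@@H]1Cl | intermediate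
20 | (2R,4S,5S,7S,8S)-2-[(1S)-1-bromopropyl]-5,7-dichloro-8-[(2Z)-pent-2-en-4-yn-1-yl]oxocan-4-yl acetate | C#C/C=C\C[C@@H]1O[C@@H]([C@@H](Br)CC)C[C@H](OC(C)=O)[C@@H](Cl)C[C@@H]1Cl | target

## Step count and risks

Total: 12 steps. Longest linear sequence: 12 steps (1 → 20).

**Step 8 (the proposed new step).** Three things can go wrong. The free C10 hydroxyl may attack C6 itself (6‑exo‑tet) to give a fused oxolane–oxane ether. Chloride may open the oxonium at C6 or C12 instead of C9, giving oxolane chlorides. The β‑bromide may reopen the oxonium to a bromonium ion. The fallback uses known chemistry, sets out from 13 and comes back at 16; it lets the C10 oxygen substituent make the C9 bond and puts chloride in afterwards with retention. Acetylation of 13 (Ac2O, pyridine) gives (4R,5S)-6-{(2R,3S,5R)-3-acetoxy-5-[(1S)-1-bromopropyl]oxolan-2-yl}-5-chlorohex-1-en-4-yl chloromethanesulfonate F1. Heating F1 with Zn(OAc)2 in AcOH/H2O (the zinc acetate ring‑expansion conditions) forms the same sulfonate‑triggered oxonium, which the neighbouring C10 acetate captures at the ring‑fusion carbon; water then opens the acetoxonium to (2R,4S,5S,7S,8S)-2-[(1S)-1-bromopropyl]-7-chloro-5-hydroxy-8-(prop-2-en-1-yl)oxocan-4-yl acetate F2. Its acyl‑shifted isomer (2R,4S,5S,7S,8S)-2-[(1S)-1-bromopropyl]-7-chloro-4-hydroxy-8-(prop-2-en-1-yl)oxocan-5-yl acetate F3 forms alongside and is re‑equilibrated (DMAP, toluene, 60 °C) and recycled. SOCl2 in 1,4‑dioxane then converts F2 into 16 with retention at C9, since neighbouring‑acetate participation, transannular ether participation and internal return all lead to double inversion. The weak point of this fallback is chloride opening of the acetoxonium at C10, which would give a regioisomer to be separated.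

**Step 1.** The α‑bromo aldehyde 3 racemises and alkylates the amine catalyst easily, and carried‑over amine can quench the phosphoric acid. The fallback makes 3 amine‑free by epoxide chemistry instead of enamine bromination; it keeps partner 2, replaces 1 by commercial (E)-pent-2-en-1-ol F4 (its only compound not drawn from the numbered list) and comes back at 3, hence 4. Shi epoxidation of F4 with the normal D‑fructose‑derived ketone and KHSO5 gives [(2R,3R)-3-ethyloxiran-2-yl]methanol F5. Ti(OiPr)4 with Et2NH2Br opens F5 at C3 with inversion to (2R,3S)-3-bromopentane-1,2-diol F6. NaIO4 on silica in CH2Cl2 cleaves the diol to 3, which is filtered, dried and used at once in the phosphoric acid‑catalysed allylboration of step 1.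

**Step 11.** The lithiated propyne is a strong base and nucleophile toward a β‑alkoxy aldehyde that also carries an acetate and three secondary halides, so elimination or acetate cleavage may compete. The fallback sets out from 17 and comes back at 20. Stork–Zhao olefination (Ph3P(CH2I)I, NaN(SiMe3)2, THF/DMPU, −78 °C) gives (2R,4S,5S,7S,8S)-2-[(1S)-1-bromopropyl]-5,7-dichloro-8-[(2Z)-3-iodoprop-2-en-1-yl]oxocan-4-yl acetate F7. Sonogashira coupling with trimethylsilylacetylene (Pd(PPh3)4, CuI, iPr2NH) gives (2R,4S,5S,7S,8S)-2-[(1S)-1-bromopropyl]-5,7-dichloro-8-[(2Z)-5-(trimethylsilyl)pent-2-en-4-yn-1-yl]oxocan-4-yl acetate F8. Bu4NF/AcOH in THF at −20 °C then gives 20.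

Further compounds
F1 | step 8 | (4R,5S)-6-{(2R,3S,5R)-3-acetoxy-5-[(1S)-1-bromopropyl]oxolan-2-yl}-5-chlorohex-1-en-4-yl chloromethanesulfonate | CC[C@H](Br)[C@H]1C[C@H](OC(C)=O)[C@H](O1)C[C@H](Cl)[C@H](OS(=O)(=O)CCl)CC=C
F2 | step 8 | (2R,4S,5S,7S,8S)-2-[(1S)-1-bromopropyl]-7-chloro-5-hydroxy-8-(prop-2-en-1-yl)oxocan-4-yl acetate | C=CC[C@@H]1O[C@@H]([C@@H](Br)CC)C[C@H](OC(C)=O)[C@@H](O)C[C@@H]1Cl
F3 | step 8 | (2R,4S,5S,7S,8S)-2-[(1S)-1-bromopropyl]-7-chloro-4-hydroxy-8-(prop-2-en-1-yl)oxocan-5-yl acetate | C=CC[C@@H]1O[C@@H]([C@@H](Br)CC)C[C@H](O)[C@@H](OC(C)=O)C[C@@H]1Cl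
F4 | step 1 | (E)-pent-2-en-1-ol | CC/C=C/CO
F5 | step 1 | [(2R,3R)-3-ethyloxiran-2-yl]methanol | CC[C@H]1O[C@@H]1CO
F6 | step 1 | (2R,3S)-3-bromopentane-1,2-diol | CC[C@H](Br)[C@H](O)CO
F7 | step 11 | (2R,4S,5S,7S,8S)-2-[(1S)-1-bromopropyl]-5,7-dichloro-8-[(2Z)-3-iodoprop-2-en-1-yl]oxocan-4-yl acetate | I/C=C\C[C@@H]1O[C@@H]([C@@H](Br)CC)C[C@H](OC(C)=O)[C@@H](Cl)C[C@@H]1Cl
F8 | step 11 | (2R,4S,5S,7S,8S)-2-[(1S)-1-bromopropyl]-5,7-dichloro-8-[(2Z)-5-(trimethylsilyl)pent-2-en-4-yn-1-yl]oxocan-4-yl acetate | C[Si](C)(C)C#C/C=C\C[C@@H]1O[C@@H]([C@@H](Br)CC)C[C@H](OC(C)=O)[C@@H](Cl)C[C@@H]1Cl
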